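## The problem

The target **11**, 2-hydroxy-4-methoxy-6-(2-oxotridecyl)benzoic acid, is a tetrasubstituted benzene with ring hydrogens only at C3 and C5. The task is therefore to place a carboxyl group, a hydroxyl, a methoxyl and a thirteen-carbon chain in the right order around one ring. There is no ring besides the benzene ring and no stereocentre, so no centre has to control another, and any carbinol centre met on the way can be carried as a racemate. The chain is joined to C6 through a methylene group and carries its ketone on the next carbon, so the ketone oxygen can reach the carboxyl carbon through a six-membered ring. The open keto acid and its enol lactone, the 3-undecylisocoumarin, are thus one dehydration apart, and acid, heat or dehydrating agents close the ring. The acid has a hydroxyl ortho and a methoxyl para to the carboxyl group and loses CO2 when heated in acid; the methylene between arene and ketone enolises easily, and the free phenol does not tolerate oxidants. The two ring oxygens at C2 and C4 differ only by one methyl group and must be told apart at some point. The enabling feature appears when the carboxyl carbon is removed: what remains is a 3,5-dioxygenated benzyl unit with a mirror plane through C6 and C3, so the two C–H positions ortho to the chain are identical. The chain oxygen at C2', carried as a hydroxyl group, can hold a metal over either of them through a six-membered metallacycle, and the lactone carbonyl that results marks the neighbouring oxygen as the one to be freed.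

## Retrosynthesis

**11 from 10.** The target is read as the hydrolysed form of the enol lactone 8-hydroxy-6-methoxy-3-undecyl-1H-isochromen-1-one **10**; in the retrosynthetic sense the bond between the enol oxygen and the carboxyl carbon is closed. This keeps acid and ketone masked in one neutral ring, without any protecting group, until the last step. The free keto acid then exists only once, under base, where it cannot re-close. The forward reaction must open a lactone whose carbonyl is deactivated by the neighbouring phenoxide, and must give the free acid without heat or strong acid.

**10 from 9.** The O–CH3 bond at C8 is cut, leading back to 6,8-dimethoxy-3-undecyl-1H-isochromen-1-one **9**. The lactone carbonyl and the peri methoxy oxygen can chelate a boron Lewis acid, so the two ethers, identical until the carboxyl carbon arrived, are now different. Differentiating the oxygens earlier, with two unlike ether groups on the starting arene, would destroy the mirror symmetry on which the key step rests. The forward reaction must cleave one aryl methyl ether and leave the other and the enol lactone alone.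

**9 from 7 (through 8).** The C3=C4 double bond is taken back to the saturated lactone 6,8-dimethoxy-3-undecylisochroman-1-one **7**. This is an oxidation-level correction and is the price of using a hydroxyl group as the directing group. A hydride-abstracting quinone was considered and set aside. Both methoxy groups are meta to C4a and cannot stabilise positive charge at C4, and the lactone carbonyl, conjugated through the ring, works against it. The radical pathway has no such demand: bromination at C4, the only benzylic position, gives the 4-bromo lactone **8**, and base removes HBr across C3–C4. The forward reaction must prefer the benzylic hydrogen over the electron-rich ring.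

**7 from 5 and 6 (key disconnection).** The aryl–carbonyl bond (C8a–C1) and the acyl–oxygen bond (C1–O2) are cut together. This gives 1-(3,5-dimethoxyphenyl)tridecan-2-ol **5** and carbon monoxide **6**. The precursor has lost the heterocycle and one carbon, and its arene is symmetric.
- Against metalation: deprotonation of a 1-alkyl-3,5-dimethoxybenzene by an organolithium goes between the two methoxy groups, which is the wrong carbon.
- Against electrophilic formylation: it would need a later oxidation and can also attack between the methoxy groups.
- Against halogenation followed by carbonylation: it takes two steps for the same bonds (kept as the fallback).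
- For the hydroxyl-directed palladation: it can only reach the two equivalent ortho positions, and it delivers the carboxyl carbon already tied into the lactone that later differentiates the oxygens.

The forward reaction must cleave a C–H bond flanked by the chain and a methoxy group, and must do so faster than palladium oxidises the secondary carbinol.

**5 from 2 and 3 (through 4).** The bond between the arene and the benzylic methylene is cut. The aryl part becomes 3,5-dimethoxyphenylmagnesium bromide **4**, made from 1-bromo-3,5-dimethoxybenzene **3**, and the chain becomes 2-undecyloxirane **2**. Cutting one bond further out, between C1' and C2' or between C2' and C3', would need a benzylic organometallic or an enolisable arylacetaldehyde; the aryl bromide and a terminal epoxide are simpler and set the oxygen at C2' directly. The forward reaction must open the epoxide only at its terminal carbon.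

**2 from 1.** The two C–O bonds of the oxirane are removed to give 1-tridecene **1**, a commercial alkene; a peracid epoxidation is all that is asked.

## Roads not taken

Alternative 1: The arene would be built, as the phenol methyl 6-[2-(tert-butyldimethylsilyloxy)tridecyl]-4-hydroxy-2-(pivaloyloxy)benzoate A1, by cutting C3–C4 and C4–C5 and returning C4 to carbon monoxide. The precursor is the enyne ester A2, in which one fully substituted carbon carries the ethynyl group, the pivalate, the methyl ester and a 1,1-disubstituted vinyl group bearing the silyloxy chain.
- Forward key step: under [Rh(CO)2Cl]2 and CO the pivalate moves to the adjacent alkyne carbon, the rhodium carbene takes up CO to give a ketene, and six-electron ring closure onto the alkene followed by tautomerisation gives A1.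
- Merits: the two ring oxygens are born different (pivalate at C2, free hydroxyl at C4 ready for methylation), and the carboxyl carbon is in place from the start, so no C–H functionalisation and no late ether differentiation are needed.
- Weak points: A2 needs a multi-step assembly around a crowded carbinol carbon, and the acyloxy shift must take place at a centre that also bears an ester. After the ring is made there remain O-methylation, desilylation, oxidation of the carbinol and cleavage of both the pivalate and a doubly ortho-substituted methyl ester. The ester cleavage must be done beside an enolisable ketone, where base can drive a Claisen-type closure onto the ester.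
- Comparison: this road is better at oxygen differentiation, but it would be roughly twice as long. The chosen plan buys the arene and spends its one demanding step on the carboxyl carbon.

Alternative 2: The ring bond C1–C6 is cut and the arene is unfolded into a polyketide chain; the key-step product is 7-hydroxy-2,2-dimethyl-5-[(2-undecyl-1,3-dioxolan-2-yl)methyl]-1,3-benzodioxin-4-one A3, and its precursor is the diketo-dioxinone A4.
- Forward key step: with Et3N the dioxinone C5 carbon adds to the outer chain ketone, water is lost and the inner ketone enolises, closing the benzene ring as a benzodioxinone.
- Merits: one mild step delivers the ring, the masked carboxyl group, a free C4 hydroxyl for methylation with the C2 oxygen held in the acetonide, and the side-chain ketone at the right oxidation level as its dioxolane. No redox correction and no selective demethylation are needed. In these two respects it is better than the chosen plan.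
- Weak points: A4 needs two C-acylations of a dioxinone enolate with a ketal-bearing acyl donor. Diketo-dioxinones are labile, both to premature cyclisation and to thermal loss of acetone. A ketal β to a ketone can eliminate under base. The end game must remove the dioxolane with aqueous acid, the very conditions under which the keto acid closes to the isocoumarin.
- Comparison: the chosen plan sets against it a shorter sequence from simple commercial materials (six steps against about eight) and a last step run in base, where the keto acid is safe.

Alternative 3: The bond between C6 and the benzylic methylene is cut together with the lactone C–O bond. The key-step product is 6,8-dimethoxy-3-undecylisocoumarin A5, which is the same compound as **9**. The precursors are 2,4-dimethoxybenzoic acid A6 and dimethylsulfoxonium 2-oxotridecylide A7.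
- Forward key step: under [Cp*RhCl2]2 and AgSbF6 the carboxylate directs rhodation of the only free ortho C–H, the ylide delivers a carbene that inserts to form the C6–CH2 bond, and the keto acid closes to the lactone.
- Merits: this is the shortest road. It needs about two steps to A5, against four to **9** in the chosen plan. It also arrives at the isocoumarin oxidation level directly, so the bromination–elimination step and its risk disappear. There is only one ortho C–H, so no symmetry argument is needed. In step and redox economy it is better than the chosen plan.
- Weak points: A6 is an electron-rich ortho-alkoxybenzoic acid of the kind that loses CO2 with silver salts on heating. Its ortho methoxy group twists the directing carboxylate. A7 is an alkyl ylide with enolisable hydrogens, a less reactive partner than the aryl ylides on which this annulation works best.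
- Comparison: the chosen plan sets against it a C–H site activated by an ortho and a para methoxy group, an arene with no carboxyl group to lose, a cheaper metal, and an independent conventional route to the same lactone **7** if the C–H step fails. It also gives access to the dihydro lactone series. Since A5 and **9** are identical, the last two steps are common to both roads.

Key step: step 3

Remark on the chemistry: the target has no stereocentre, so **2**, **5** and **7** are carried as racemates and **8** as a racemic mixture of diastereomers; C3 becomes trigonal in step 4.

## Route

Step 1
Reactants: 1 1-tridecene
Product: 2 2-undecyloxirane (racemic)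
Conditions: mCPBA (1.2 equiv), CH2Cl2, 0 °C to rt
Reagents that add atoms: mCPBA (3-chloroperoxybenzoic acid), OOC(=O)c1cccc(Cl)c1
Why: Prilezhaev epoxidation of a monosubstituted alkene by a peracid is general. The concerted oxygen transfer sets the one stereocentre without control, so 2 is racemic; this carbon ends as the ketone carbon.

Step 2
Reactants: 2 2-undecyloxirane; 3 1-bromo-3,5-dimethoxybenzene
Product: 5 1-(3,5-dimethoxyphenyl)tridecan-2-ol (racemic), via 3,5-dimethoxyphenylmagnesium bromide 4 (not isolated)
Conditions: 3, Mg, I2 (cat.), THF, reflux; then CuI (10 mol%), 2, THF, −30 to 0 °C; H2O (aq. NH4Cl work-up)
Reagents that add atoms: none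
Why: Magnesium insertion gives the aryl Grignard reagent 4, and under CuI catalysis the derived arylcopper species opens the terminal epoxide by SN2 attack at the unsubstituted carbon (copper-catalysed Grignard–epoxide coupling). Low temperature and the copper catalyst hold back bromohydrin formation and Lewis-acid rearrangement of 2; the carbinol centre comes from racemic 2 and is not controlled.

Step 3
Reactants: 5 1-(3,5-dimethoxyphenyl)tridecan-2-ol; 6 carbon monoxide
Product: 7 6,8-dimethoxy-3-undecylisochroman-1-one (racemic)
Conditions: Pd(OAc)2 (10 mol%), N-(menthyloxycarbonyl)-L-leucine (20 mol%), AgOAc (3 equiv), Li2CO3 (1 equiv), CO (1 atm), ClCH2CH2Cl, 110 °C, sealed vessel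
Reagents that add atoms: none
Why: The reaction type is the hydroxyl-directed ortho C–H carbonylation of 2-arylethanols to isochroman-1-ones under divalent palladium with a mono-N-protected amino acid ligand, known mainly for tertiary carbinols; the secondary carbinol 5 is a harder member of the same class. The alkoxide of 5 binds palladium, and ligand-assisted concerted metalation–deprotonation, with the N-acyl group of the ligand as internal base, cleaves an ortho C–H bond to give a six-membered palladacycle. CO inserts into the aryl–palladium bond, and C–O reductive elimination from the acyl palladium alkoxide closes the six-membered lactone (attack of the tethered alkoxide on the acyl carbon, formally 6-exo-trig); AgOAc returns zerovalent palladium to the divalent state. No stereocentre is formed: C3 keeps the racemic configuration of 5 and is removed in step 4. Regioselectivity is not in question, because the mirror plane of the 3,5-dimethoxybenzyl group makes the two ortho C–H bonds identical and the third ring C–H, between the methoxy groups, cannot be reached through a six-membered palladacycle. The reacting carbon is ortho to one methoxy group and para to the other, which favours palladation electronically although the site is flanked on both sides. The selectivity that matters is C–H cleavage against β-hydride elimination from the palladium alkoxide, which would oxidise 5 to the ketone; the amino acid ligand, which speeds up the metalation, together with the CO atmosphere and the carbonate base, is there to secure it.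

Step 4
Reactants: 7 6,8-dimethoxy-3-undecylisochroman-1-one
Product: 9 6,8-dimethoxy-3-undecyl-1H-isochromen-1-one, via 4-bromo-6,8-dimethoxy-3-undecylisochroman-1-one 8 (not isolated)
Conditions: NBS (1.05 equiv), AIBN (5 mol%), PhCF3, 85 °C, hν; then Et3N (3 equiv), rt to 60 °C
Reagents that add atoms: none
Why: Wohl–Ziegler bromination takes a benzylic hydrogen at C4, the only benzylic position, to give 8, and Et3N then removes HBr across C3–C4 by E2 elimination to the conjugated pyranone; bromination–dehydrobromination is the usual way from 3,4-dihydroisocoumarins to isocoumarins. The lactone carbonyl lowers the nucleophilicity of the ring, and a non-polar solvent with radical initiation keeps ionic ring bromination back. The racemic centre at C3 disappears here.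

Step 5
Reactants: 9 6,8-dimethoxy-3-undecyl-1H-isochromen-1-one
Product: 10 8-hydroxy-6-methoxy-3-undecyl-1H-isochromen-1-one
Conditions: BCl3 (1 M in CH2Cl2, 1.5 equiv), CH2Cl2, −78 to 0 °C; then H2O
Reagents that add atoms: none
Why: BCl3 is held between the lactone carbonyl and the peri methoxy oxygen in a six-membered chelate, and chloride removes the methyl group of that ether only (chelation-controlled demethylation of an aryl methyl ether ortho to a carbonyl). The C6 methoxy group has no such neighbour and stays.

Step 6
Reactants: 10 8-hydroxy-6-methoxy-3-undecyl-1H-isochromen-1-one
Product: 11 2-hydroxy-4-methoxy-6-(2-oxotridecyl)benzoic acid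
Conditions: KOH (2 M aq., 5 equiv), EtOH, 70 °C; then 1 M HCl to pH 2–3 at 0 °C, extraction with EtOAc, no heating
Reagents that add atoms: water, O (supplied as hydroxide from KOH, [K+].[OH-])
Why: Saponification of the enol lactone: hydroxide adds to the lactone carbonyl, and ring opening releases an enolate that becomes the ketone, so the opening is not reversed in base. Cold acidification to the free acid is meant to avoid acid-catalysed re-closure and decarboxylation.

## Compound list

1 | 1-tridecene | CCCCCCCCCCCC=C | starting material
2 | 2-undecyloxirane (1,2-epoxytridecane), racemic | CCCCCCCCCCCC1CO1 | intermediate
3 | 1-bromo-3,5-dimethoxybenzene | COc1cc(Br)cc(OC)c1 | starting material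
4 | 3,5-dimethoxyphenylmagnesium bromide | COc1cc([Mg]Br)cc(OC)c1 | intermediate (not isolated)
5 | 1-(3,5-dimethoxyphenyl)tridecan-2-ol, racemic | CCCCCCCCCCCC(O)Cc1cc(OC)cc(OC)c1 | intermediate
6 | carbon monoxide | [C-]#[O+] | starting material
7 | 6,8-dimethoxy-3-undecylisochroman-1-one, racemic | CCCCCCCCCCCC1Cc2cc(OC)cc(OC)c2C(=O)O1 | intermediate
8 | 4-bromo-6,8-dimethoxy-3-undecylisochroman-1-one, racemic mixture of diastereomers | CCCCCCCCCCCC1OC(=O)c2c(OC)cc(OC)cc2C1Br | intermediate (not isolated)
9 | 6,8-dimethoxy-3-undecyl-1H-isochromen-1-one | CCCCCCCCCCCc1cc2cc(OC)cc(OC)c2c(=O)o1 | intermediate
10 | 8-hydroxy-6-methoxy-3-undecyl-1H-isochromen-1-one | CCCCCCCCCCCc1cc2cc(OC)cc(O)c2c(=O)o1 | intermediate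
11 | 2-hydroxy-4-methoxy-6-(2-oxotridecyl)benzoic acid | CCCCCCCCCCCC(=O)Cc1cc(OC)cc(O)c1C(=O)O | target

## Step count and risk

Total steps: 6. Longest linear sequence: 6 steps (1 → 2 → 5 → 7 → 9 → 10 → 11).

**Step 3 (key step).** The most likely failure is oxidation of the secondary carbinol: β-hydride elimination from the palladium alkoxide may outrun C–H cleavage, the more so because the C–H bond is flanked on both sides. Reduction of the catalyst to palladium metal under CO before turnover is the second concern.

The fallback sets out from 5 and returns at 7. Electrophilic bromination of 5 with NBS in MeCN at 0 °C should go para to one methoxy group and ortho to the chain, again at either of two equivalent positions, to give 1-(2-bromo-3,5-dimethoxyphenyl)tridecan-2-ol F1. Carbonylative lactonisation under zerovalent palladium (Pd(OAc)2, 1,1'-bis(diphenylphosphino)ferrocene, CO, Et3N, DMF, 100 °C) then proceeds by oxidative addition, CO insertion and capture of the acyl palladium by the tethered hydroxyl, and closes the same lactone 7. No oxidant is present, so the carbinol is not at risk.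

**Step 4.** Ionic bromination of the dimethoxy ring at C5 or C7 may compete with the radical reaction at C4, and a second bromination at C4 is possible.

The fallback sets out from 7 and returns at 9; it moves the oxidation from C4 to the carbinol carbon. Aminolysis of 7 with Me2NH·HCl and AlMe3 in toluene should open the lactone to 2-(2-hydroxytridecyl)-4,6-dimethoxy-N,N-dimethylbenzamide F2. Dess–Martin oxidation gives 2,4-dimethoxy-N,N-dimethyl-6-(2-oxotridecyl)benzamide F3. Heating F3 in acetic acid closes the enol onto the amide with loss of dimethylamine, the usual way from such keto amides to isocoumarins, and gives 9.

**Step 6.** Opening may be slow because the phenoxide deactivates the lactone carbonyl. During acidification the keto acid may re-close to 10 or lose CO2.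

The fallback sets out from 10 and returns at 11; it releases the acid under neutral conditions. Opening of 10 with sodium benzyloxide (BnOH, NaH, THF, 0 °C to rt) should give benzyl 2-hydroxy-4-methoxy-6-(2-oxotridecyl)benzoate F4. Hydrogenolysis (H2, 10% Pd/C, EtOAc, rt) then gives 11 without aqueous acid or heat.

**Step 2.** Bromide from the magnesium salts may open the epoxide, the epoxide may rearrange to the aldehyde under Lewis acid before aryl transfer, and the Grignard reagent may couple with itself during its formation.

The fallback sets out from 3 (through 4) and returns at 5; it reverses the roles so that a primary alkyl Grignard reagent, the best nucleophile for this coupling, opens the epoxide. Reagent 4 is allylated with allyl bromide to 1,3-dimethoxy-5-(prop-2-en-1-yl)benzene F5. Epoxidation with mCPBA gives 2-(3,5-dimethoxybenzyl)oxirane F6. Decylmagnesium bromide with CuI (10 mol%) in THF at −30 °C opens F6 at the terminal carbon to give 5.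

## Further compounds

F1 | step 3 | 1-(2-bromo-3,5-dimethoxyphenyl)tridecan-2-ol, racemic | CCCCCCCCCCCC(O)Cc1cc(OC)cc(OC)c1Br
F2 | step 4 | 2-(2-hydroxytridecyl)-4,6-dimethoxy-N,N-dimethylbenzamide, racemic | CCCCCCCCCCCC(O)Cc1cc(OC)cc(OC)c1C(=O)N(C)C
F3 | step 4 | 2,4-dimethoxy-N,N-dimethyl-6-(2-oxotridecyl)benzamide | CCCCCCCCCCCC(=O)Cc1cc(OC)cc(OC)c1C(=O)N(C)C
F4 | step 6 | benzyl 2-hydroxy-4-methoxy-6-(2-oxotridecyl)benzoate | CCCCCCCCCCCC(=O)Cc1cc(OC)cc(O)c1C(=O)OCc1ccccc1
F5 | step 2 | 1,3-dimethoxy-5-(prop-2-en-1-yl)benzene | C=CCc1cc(OC)cc(OC)c1
F6 | step 2 | 2-(3,5-dimethoxybenzyl)oxirane, racemic | COc1cc(CC2CO2)cc(OC)c1
A1 | alternative 1 | methyl 6-[2-(tert-butyldimethylsilyloxy)tridecyl]-4-hydroxy-2-(pivaloyloxy)benzoate, racemic | COC(=O)c1c(OC(=O)C(C)(C)C)cc(O)cc1CC(O[Si](C)(C)C(C)(C)C)CCCCCCCCCCC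
A2 | alternative 1 | methyl 5-(tert-butyldimethylsilyloxy)-2-ethynyl-3-methylidene-2-(pivaloyloxy)hexadecanoate, mixture of stereoisomers | C#CC(OC(=O)C(C)(C)C)(C(=O)OC)C(=C)CC(O[Si](C)(C)C(C)(C)C)CCCCCCCCCCC
A3 | alternative 2 | 7-hydroxy-2,2-dimethyl-5-[(2-undecyl-1,3-dioxolan-2-yl)methyl]-1,3-benzodioxin-4-one | CC1(C)OC(=O)c2c(CC3(CCCCCCCCCCC)OCCO3)cc(O)cc2O1
A4 | alternative 2 | 6-[2,4-dioxo-5-(2-undecyl-1,3-dioxolan-2-yl)pentyl]-2,2-dimethyl-1,3-dioxin-4-one | CC1(C)OC(=O)C=C(CC(=O)CC(=O)CC2(CCCCCCCCCCC)OCCO2)O1
A5 | alternative 3 | 6,8-dimethoxy-3-undecylisocoumarin (identical with 9) | CCCCCCCCCCCc1cc2cc(OC)cc(OC)c2c(=O)o1
A6 | alternative 3 | 2,4-dimethoxybenzoic acid | COc1ccc(C(=O)O)c(OC)c1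
A7 | alternative 3 | dimethylsulfoxonium 2-oxotridecylide | CCCCCCCCCCCC(=O)C=S(C)(C)=O
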